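**Target:** CNP0156395.0, 5,7-dihydroxy-2-(5-hydroxy-2,4-dimethoxyphenyl)-3,6,8-trimethoxy-4H-chromen-4-one (compound 20).

## Analysis of the target

Compound 20 is a flavone: a benzo ring A fused to a 4-pyranone ring C, which carries an aryl ring B at C2. Ring A is fully substituted (C5-OH, C6-OMe, C7-OH, C8-OMe, plus the two ring-fusion atoms C4a and C8a). Ring C bears a methoxy group at C3, and ring B is a 2',4'-dimethoxy-5'-hydroxyphenyl group. There is no stereocentre, so every difficulty is one of placement: eight oxygen substituents, three free phenols and five methyl ethers, each at a fixed position. The free phenols make the molecule electron-rich and prone to oxidation in base, and the pyranone can open and reclose under forcing acid or base (Wessely–Moser isomerisation). The alternating OH/OMe pattern on ring A rules out late selective methylation or demethylation, and the C3 methoxy group must be carried through ring C formation. The route rests on two features. First, C4 is a bare carbonyl carbon sitting between C4a and C3. Second, ring A taken as a fragment is symmetric about the C4a–C7 axis: the oxygens on C5 and C8a are equivalent, as are the methoxy groups on C6 and C8. C4 can therefore be brought in as carbon monoxide, and either flanking oxygen of ring A may become O1.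

## Retrosynthetic reasoning

**20 ⇒ 18 (O1–C2 and four O-protecting groups).** The pyranone is opened at its enol-ether bond O1–C2. This gives the 2-methoxy-1,3-diketone 18, in which the C5, C7 and C8a oxygens of ring A and the C5' oxygen of ring B are all acetal-protected. Cyclodehydration of an ortho-hydroxyaryl 1,3-diketone is the most dependable flavone closure. Because ring A of 18 is symmetric, whichever ortho oxygen attacks, the same product forms. Using four identical acid-labile acetals means unmasking (to the free tetraol 19) and ring closure happen in the same flask, with no separate deprotection step.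

**18 ⇒ 8 + 15 + 16 (C4a–C4 and C4–C3).** Both bonds to C4 are cut. This leaves aryl iodide 8 (ring A with its full oxygen pattern), ketone 15 (ring B, C2, C3 and the C3 methoxy group) and carbon monoxide 16. The cut is made here because C4 carries nothing but oxygen, so it is the one skeletal atom that a gas can supply. The two aromatic halves are of similar size and are made independently. Ketone 15 has a single enolisable position, the future C3, and 8 is symmetric, so the coupling has no regiochemical choice. A cut at C2–C3 or C2–C1' would require an acyl group to be built on the crowded C4a position of a desymmetrised ring A first. The forward reaction needs palladium to insert into a di-ortho-substituted C–I bond, take up 16, and transfer the aroyl group to the carbon of enolate 17.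

**8 ⇒ 6 (C4a–I).** The iodine is traced to the only aromatic C–H of 6. That hydrogen lies between two acetal oxygens, the best possible site for directed lithiation (aryllithium 7), so the iodination needs no selectivity beyond what the substrate provides.

**6 ⇒ 5 ⇒ 3 (two O-acetals, then two aryl C–O bonds).** The two new acetals come from diol 5. Its two hydroxyls are traced to the two C–Br bonds of 3 through a bis-boronate (4). Swapping C–Br for C–O by way of boron is preferred to direct oxygenation of the arene, which would attack the wrong positions or over-oxidise.

**3 ⇒ 2 ⇒ 1 (two aryl C–Br bonds, one O-acetal).** Both bromines enter by electrophilic substitution of 2. Each goes ortho to one methoxy group and para to the other. The position para to the central oxygen stays free, because that oxygen is twisted out of conjugation by its two neighbours. Compound 2 is the acetal of the commercial phenol 1, which already holds the three contiguous oxygens of C6, C7 and C8.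

**15 ⇒ 12 + 13 (aryl–acyl bond).** The ketone is cut between ring B and its carbonyl carbon. The aryl unit comes from bromide 12 through lithium exchange (aryllithium 14), and the methoxyacetyl unit from the N-methoxy-N-methyl amide 13. This avoids a Lewis-acid acylation, which would threaten the ethers.

**12 ⇒ 11 ⇒ 9 (O-acetal, then aryl C–O from aryl C–CHO).** The C5' oxygen is traced to the formyl group of the commercial aldehyde 9 through oxidative aryl migration (formate 10, phenol 11). The bromine of 9 already sits where the ketone carbon must go.

## Alternatives that were turned down

**Alternative 1:** Ring C is disconnected at C4–C4a and O1–C2 in one thermal operation. The free symmetric triol A2 (2,4-dimethoxybenzene-1,3,5-triol) is heated with the alpha-methoxy beta-keto ester A3. Loss of ethanol gives an acylketene that acylates the ring carbon of A2. The neighbouring hydroxyl then condenses onto the aryl ketone, giving flavone A1, the 5'-O-benzyl ether of the target, and one hydrogenolysis finishes.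
- For: ring A needs no protecting groups, the 5- and 7-hydroxyls are free from the start, and the symmetry of A2 removes any regiochemical question. On step count this plan is stronger than the chosen one, by roughly the acetal and iodination steps.
- Against: a pentaoxygenated, air-sensitive triol must survive temperatures near 200 °C. An alpha-substituted keto ester forms its acylketene reluctantly. C-acylation leading to the chromone competes with O-acylation and with phenol attack on the ketone, which leads to the isomeric coumarin, and only the temperature decides between them. A2 would in any case come from the same series as 6.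
- Comparison: the chosen route gives up a few steps. In return, C4 arrives as 16 attached to a defined carbon of 8, so no coumarin manifold exists, and the coupling runs at moderate temperature on fully protected partners.

**Alternative 2:** Only O1–C2 is disconnected. Ynone A5 is treated with iodine monochloride A6. The activated alkyne is attacked by one of the two equivalent ortho methoxy oxygens, chloride removes the methyl group, and the 3-iodochromone A4 results.
- For: this ring closure is mild and of a very reliable class, and the symmetry again removes the choice of oxygen. On the robustness of the ring-forming event it is stronger than a carbonylative coupling at a hindered iodide.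
- Against: A4 has the wrong group at three kinds of position. C3 carries iodine where a methoxy group is needed, C5 carries a methyl ether where a phenol is needed, and two benzyl ethers remain. Forming a C–O bond at C3, between the C4 carbonyl and an ortho-substituted ring B, has to compete with reduction and with methoxide attack on the pyranone. Selective 5-O-demethylation and hydrogenolysis follow. The electron-rich ring B, with open C3' and C6' positions, is also exposed to iodination by A6.
- Comparison: the chosen route brings the C3 methoxy group in with 15 and ends one step after the key step, against three or more here.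

**Alternative 3:** Ring A is built de novo, disconnecting C4a–C5. The 4-hydroxycyclobutenone A8, carrying a pyranone at C4, is heated. Four-electron ring opening gives a dienylketene, whose ketene carbon closes onto the pyranone carbon by six-electron electrocyclisation. Tautomerisation delivers the 5,8-hydroquinone A7.
- For: no aromatic substitution chemistry is needed, and every oxygen of ring A is placed by construction. On independence from arene functionalisation this plan is stronger than the chosen one.
- Against: it needs a pyranone metallated next to its ring oxygen while carrying its own carbonyl, and an addition to a squaric ester with two different alkoxy groups at the correct carbonyl, otherwise the C6 and C7 substituents are exchanged. The product A7 is an oxidation-prone hydroquinone that must then be methylated at O8 but not at O5, and debenzylated.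
- Comparison: the chosen route uses two symmetric or singly reactive aromatic fragments made from simple arenes (1 and 9) and confines its risk to one catalytic step, where this plan spreads risk over several.

Key step: step 9

Remark on the chemistry: all four oxygens that end as free phenols or as O1 are carried as methoxymethyl (MOM) ethers, so that one acid step at the end both unmasks and cyclises; compounds 1, 9 and 13 are taken to be catalogue compounds.

## Route

**Step 1**
Reactants: 1 2,6-dimethoxyphenol
Product: 2 1,3-dimethoxy-2-(methoxymethoxy)benzene
Conditions: NaH, MOMCl, DMF, 0 °C to rt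
Reagents that add atoms: chloromethyl methyl ether (MOMCl), COCCl
Why: Williamson-type O-alkylation of the sodium phenoxide by the reactive alpha-chloro ether. The new acetal oxygen, flanked by two methoxy groups, is pushed out of the ring plane, which leaves the methoxy groups in control of the next step.

**Step 2**
Reactants: 2 1,3-dimethoxy-2-(methoxymethoxy)benzene
Product: 3 1,5-dibromo-2,4-dimethoxy-3-(methoxymethoxy)benzene
Conditions: NBS (2.1 equiv), MeCN, 0 °C to rt, dark
Reagents that add atoms: N-bromosuccinimide, O=C1CCC(=O)N1Br
Why: Electrophilic aromatic bromination, twice. Each bromine should enter ortho to one methoxy group and para to the other, as is usual for 1,2,3-trialkoxybenzenes, while the position para to the twisted central oxygen is meta to both methoxy groups and should stay free. NBS gives succinimide and no HBr, so the acetal should survive.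

**Step 3**
Reactants: 3 1,5-dibromo-2,4-dimethoxy-3-(methoxymethoxy)benzene
Product: 5 4,6-dimethoxy-5-(methoxymethoxy)benzene-1,3-diol, via the bis(pinacol boronate) 4 (not isolated)
Conditions: B2pin2, PdCl2(dppf) (5 mol %), KOAc, dioxane, 90 °C; then 30% H2O2, NaOH, THF/H2O, 0 °C; NH4Cl (aq), under argon
Reagents that add atoms: hydrogen peroxide, OO (both phenol oxygens); bis(pinacolato)diboron, CC1(C)OB(B2OC(C)(C)C(C)(C)O2)OC1(C)C (boron of intermediate 4 only)
Why: Twofold Miyaura borylation, each C–Br bond having only one ortho substituent, then oxidation of the aryl boronates by aryl migration from boron to peroxide oxygen and hydrolysis. The new hydroxyls are meta to each other, so no quinone can form directly.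

**Step 4**
Reactants: 5 4,6-dimethoxy-5-(methoxymethoxy)benzene-1,3-diol
Product: 6 2,4-dimethoxy-1,3,5-tris(methoxymethoxy)benzene
Conditions: NaH (2.5 equiv), MOMCl (2.4 equiv), DMF, 0 °C to rt
Reagents that add atoms: chloromethyl methyl ether (MOMCl), COCCl
Why: Double Williamson-type O-alkylation. Each phenol has one open ortho position and should alkylate readily.

**Step 5**
Reactants: 6 2,4-dimethoxy-1,3,5-tris(methoxymethoxy)benzene
Product: 8 1-iodo-3,5-dimethoxy-2,4,6-tris(methoxymethoxy)benzene, via the aryllithium 7 (not isolated)
Conditions: n-BuLi, THF, 0 °C; then I2, THF, −78 °C to rt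
Reagents that add atoms: iodine, II
Why: Directed ortho-metalation at the only aromatic C–H, which is acidified and chelated by two flanking acetal oxygens, followed by iodine quench of the aryllithium. No other site can be deprotonated.

**Step 6**
Reactants: 9 5-bromo-2,4-dimethoxybenzaldehyde
Product: 11 5-bromo-2,4-dimethoxyphenol, via the aryl formate 10 (not isolated)
Conditions: mCPBA, CH2Cl2, 0 °C to rt; then K2CO3, MeOH, rt
Reagents that add atoms: 3-chloroperoxybenzoic acid (mCPBA), O=C(OO)c1cccc(Cl)c1
Why: Dakin-type Baeyer–Villiger oxidation. The aryl group, with methoxy groups ortho and para to the formyl carbon, migrates in preference to hydrogen, and the formate is removed by methanolysis.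

**Step 7**
Reactants: 11 5-bromo-2,4-dimethoxyphenol
Product: 12 1-bromo-2,4-dimethoxy-5-(methoxymethoxy)benzene
Conditions: NaH, MOMCl, DMF, 0 °C to rt
Reagents that add atoms: chloromethyl methyl ether (MOMCl), COCCl
Why: Williamson-type O-alkylation of the phenoxide. The acetal is stable to the organolithium and basic steps that follow.

**Step 8**
Reactants: 12 1-bromo-2,4-dimethoxy-5-(methoxymethoxy)benzene; 13 N,2-dimethoxy-N-methylacetamide
Product: 15 1-[2,4-dimethoxy-5-(methoxymethoxy)phenyl]-2-methoxyethan-1-one, via the aryllithium 14 (not isolated)
Conditions: n-BuLi, THF, −78 °C; then 13, −78 to 0 °C; NH4Cl (aq)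
Reagents that add atoms: none
Why: Bromine–lithium exchange followed by Weinreb ketone synthesis. The chelated tetrahedral adduct does not collapse until the quench, so a second addition is excluded and the alpha-methoxy ketone is released on work-up.

**Step 9**
Reactants: 8 1-iodo-3,5-dimethoxy-2,4,6-tris(methoxymethoxy)benzene; 15 1-[2,4-dimethoxy-5-(methoxymethoxy)phenyl]-2-methoxyethan-1-one; 16 carbon monoxide
Product: 18 1-[2,4-dimethoxy-5-(methoxymethoxy)phenyl]-3-[3,5-dimethoxy-2,4,6-tris(methoxymethoxy)phenyl]-2-methoxypropane-1,3-dione (racemic at C2, enolisable), via the sodium enolate 17 (not isolated)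
Conditions: 15 (2 equiv), NaN(SiMe3)2 (2 equiv), THF, 0 °C; then 8, Pd(dba)2 (5 mol %), 1,3-bis(diphenylphosphino)propane (5 mol %), CO (1 atm), THF, 80 °C, sealed; NH4Cl (aq)
Reagents that add atoms: none
Why: This is a carbonylative alpha-arylation of a ketone enolate, the known palladium route from aryl iodides, CO and aryl ketones to 1,3-diketones. Zerovalent palladium inserts into the C–I bond of 8, and 16 then migrates into the crowded aryl–palladium bond, which the two ortho acetal oxygens favour because the aroyl ligand moves the bulk one atom away from the metal. Enolate 17 replaces iodide on the divalent aroylpalladium complex and reductive elimination forms C3–C4, so C4a–C4 and C4–C3 are both made in one catalytic cycle, with the chelating diphosphine holding acyl and enolate cis. The 2-methoxy-1,3-diketone is more acidic than 15 and is deprotonated at once by the second equivalent of 17, which makes the sequence irreversible and shields the product from further acylation; the quench releases 18 and returns one equivalent of 15. No ring is closed, and the only sp3 centre formed, C3, is enolisable and becomes sp2 in step 10, so no stereocontrol is needed. Two selectivities are required: carbonylative over direct arylation, secured by the di-ortho-substituted iodide, which slows direct enolate capture at aryl–palladium; and C- over O-acylation, for which the palladium-bound enolate pathway is relied on. Regiochemistry is fixed by the substrates, since 15 has a single enolisable position and 8 is symmetric.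

**Step 10**
Reactants: 18 1-[2,4-dimethoxy-5-(methoxymethoxy)phenyl]-3-[3,5-dimethoxy-2,4,6-tris(methoxymethoxy)phenyl]-2-methoxypropane-1,3-dione
Product: 20 5,7-dihydroxy-2-(5-hydroxy-2,4-dimethoxyphenyl)-3,6,8-trimethoxy-4H-chromen-4-one, via the tetraol diketone 19 (not isolated)
Conditions: conc. HCl, MeOH, 60 °C
Reagents that add atoms: none
Why: Acetal methanolysis should free four phenols; one of the two equivalent ortho hydroxyls of ring A then adds to the ring B ketone (6-exo-trig hemiketal) and acid-catalysed dehydration gives the pyranone, the standard cyclodehydration of ortho-hydroxyaryl 1,3-diketones to flavones. The other ortho hydroxyl becomes the chelated 5-OH, and because ring A is symmetric any acid-induced ring opening and reclosure would return the same compound.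

## Compound list

1 | 2,6-dimethoxyphenol | COc1cccc(OC)c1O | starting material
2 | 1,3-dimethoxy-2-(methoxymethoxy)benzene | COCOc1c(OC)cccc1OC | intermediate
3 | 1,5-dibromo-2,4-dimethoxy-3-(methoxymethoxy)benzene | COCOc1c(OC)c(Br)cc(Br)c1OC | intermediate
4 | 2,2'-[4,6-dimethoxy-5-(methoxymethoxy)-1,3-phenylene]bis(4,4,5,5-tetramethyl-1,3,2-dioxaborolane) | COCOc1c(OC)c(B2OC(C)(C)C(C)(C)O2)cc(B2OC(C)(C)C(C)(C)O2)c1OC | intermediate (not isolated)
5 | 4,6-dimethoxy-5-(methoxymethoxy)benzene-1,3-diol | COCOc1c(OC)c(O)cc(O)c1OC | intermediate
6 | 2,4-dimethoxy-1,3,5-tris(methoxymethoxy)benzene | COCOc1cc(OCOC)c(OC)c(OCOC)c1OC | intermediate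
7 | [3,5-dimethoxy-2,4,6-tris(methoxymethoxy)phenyl]lithium | [Li]c1c(OCOC)c(OC)c(OCOC)c(OC)c1OCOC | intermediate (not isolated)
8 | 1-iodo-3,5-dimethoxy-2,4,6-tris(methoxymethoxy)benzene | COCOc1c(I)c(OCOC)c(OC)c(OCOC)c1OC | intermediate
9 | 5-bromo-2,4-dimethoxybenzaldehyde | COc1cc(OC)c(C=O)cc1Br | starting material
10 | 5-bromo-2,4-dimethoxyphenyl formate | COc1cc(OC)c(OC=O)cc1Br | intermediate (not isolated)
11 | 5-bromo-2,4-dimethoxyphenol | COc1cc(OC)c(O)cc1Br | intermediate
12 | 1-bromo-2,4-dimethoxy-5-(methoxymethoxy)benzene | COCOc1cc(Br)c(OC)cc1OC | intermediate
13 | N,2-dimethoxy-N-methylacetamide | COCC(=O)N(C)OC | starting material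
14 | [2,4-dimethoxy-5-(methoxymethoxy)phenyl]lithium | [Li]c1cc(OCOC)c(OC)cc1OC | intermediate (not isolated)
15 | 1-[2,4-dimethoxy-5-(methoxymethoxy)phenyl]-2-methoxyethan-1-one | COCC(=O)c1cc(OCOC)c(OC)cc1OC | intermediate
16 | carbon monoxide | [C-]#[O+] | starting material
17 | sodium (Z)-1-[2,4-dimethoxy-5-(methoxymethoxy)phenyl]-2-methoxyethen-1-olate (Z expected from chelation; geometry without consequence) | [Na+].CO/C=C(\[O-])c1cc(OCOC)c(OC)cc1OC | intermediate (not isolated)
18 | 1-[2,4-dimethoxy-5-(methoxymethoxy)phenyl]-3-[3,5-dimethoxy-2,4,6-tris(methoxymethoxy)phenyl]-2-methoxypropane-1,3-dione (racemic) | COCOc1c(C(=O)C(OC)C(=O)c2cc(OCOC)c(OC)cc2OC)c(OCOC)c(OC)c(OCOC)c1OC | intermediate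
19 | 1-(5-hydroxy-2,4-dimethoxyphenyl)-2-methoxy-3-(2,4,6-trihydroxy-3,5-dimethoxyphenyl)propane-1,3-dione (racemic) | COc1cc(OC)c(C(=O)C(OC)C(=O)c2c(O)c(OC)c(O)c(OC)c2O)cc1O | intermediate (not isolated)
20 | 5,7-dihydroxy-2-(5-hydroxy-2,4-dimethoxyphenyl)-3,6,8-trimethoxy-4H-chromen-4-one | COc1cc(OC)c(-c2oc3c(OC)c(O)c(OC)c(O)c3c(=O)c2OC)cc1O | target

## Step count and risk

Total step count: 10. Longest linear sequence: 7 steps (1 → 2 → 3 → 5 → 6 → 8 → 18 → 20). The ring B arm (9 → 11 → 12 → 15) is 3 steps before the junction.

**Step 9 (key step).** The most likely failure is slow oxidative addition or slow CO uptake at the electron-rich, di-ortho-substituted iodide, so that reduction of the C–I bond back to the arene overtakes coupling. The second risk is transfer of the hindered aroyl group to the enolate oxygen, not to carbon, giving an enol ester. The fallback builds the same bonds by polar chemistry. It sets out from 6: lithiation as in step 5 gives 7, and a DMF quench should give 3,5-dimethoxy-2,4,6-tris(methoxymethoxy)benzaldehyde F1. Aldol addition of enolate 17 (from 15 and NaN(SiMe3)2, THF, −78 °C) to F1 should give 3-hydroxy-1-[2,4-dimethoxy-5-(methoxymethoxy)phenyl]-3-[3,5-dimethoxy-2,4,6-tris(methoxymethoxy)phenyl]-2-methoxypropan-1-one F2 as a mixture of racemic diastereomers. Oxidation of the secondary alcohol with Dess–Martin periodinane returns to the route at 18.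

**Step 3.** The second borylation may stall, or C–Br may be reduced to C–H at one site. The very electron-rich diol may also be over-oxidised by basic peroxide if air is admitted. The fallback drops boron and peroxide and forms both C–O bonds directly. It sets out from 3 and uses hydroxide cross-coupling (Pd2(dba)3, 2-di-tert-butylphosphino-2',4',6'-triisopropylbiphenyl, KOH, dioxane/H2O, 100 °C, acidification under argon), coming back at 5. This detour makes no new compound (F0).

**Step 8.** The aryllithium 14 may take a proton from the alpha-methylene of 13 and not add to the carbonyl, which returns the debrominated arene. The fallback changes both metal and electrophile. It sets out from 12: magnesium insertion (Mg, THF) should give [2,4-dimethoxy-5-(methoxymethoxy)phenyl]magnesium bromide F3. Addition to methoxyacetonitrile and cold aqueous citric acid work-up should give, through 1-[2,4-dimethoxy-5-(methoxymethoxy)phenyl]-2-methoxyethan-1-imine F4, the ketone, coming back at 15.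

**Step 10.** In hot acidic methanol, solvolytic cleavage of the 1,3-diketone may compete before the ring closes, or the acetals may be lost incompletely so that partly protected flavones accumulate. The fallback separates the two events in non-nucleophilic media. It sets out from 18: Me3SiBr in CH2Cl2 at −30 to 0 °C should remove the four acetals, and 19 is isolated. Dehydration with catalytic TsOH in toluene at 80 °C then comes back at 20. This detour makes no new compound (F0).

## Further compounds

F1 | step 9 | 3,5-dimethoxy-2,4,6-tris(methoxymethoxy)benzaldehyde | COCOc1c(C=O)c(OCOC)c(OC)c(OCOC)c1OC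
F2 | step 9 | 3-hydroxy-1-[2,4-dimethoxy-5-(methoxymethoxy)phenyl]-3-[3,5-dimethoxy-2,4,6-tris(methoxymethoxy)phenyl]-2-methoxypropan-1-one (racemic diastereomer mixture) | COCOc1c(C(O)C(OC)C(=O)c2cc(OCOC)c(OC)cc2OC)c(OCOC)c(OC)c(OCOC)c1OC
F0 | step 3 | none | none
F3 | step 8 | [2,4-dimethoxy-5-(methoxymethoxy)phenyl]magnesium bromide | Br[Mg]c1cc(OCOC)c(OC)cc1OC
F4 | step 8 | 1-[2,4-dimethoxy-5-(methoxymethoxy)phenyl]-2-methoxyethan-1-imine | COCC(=N)c1cc(OCOC)c(OC)cc1OC
F0 | step 10 | none | none
A1 | alternative 1 | 2-[5-(benzyloxy)-2,4-dimethoxyphenyl]-5,7-dihydroxy-3,6,8-trimethoxy-4H-chromen-4-one | COc1cc(OC)c(-c2oc3c(OC)c(O)c(OC)c(O)c3c(=O)c2OC)cc1OCc1ccccc1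
A2 | alternative 1 | 2,4-dimethoxybenzene-1,3,5-triol | COc1c(O)cc(O)c(OC)c1O
A3 | alternative 1 | ethyl 3-[5-(benzyloxy)-2,4-dimethoxyphenyl]-2-methoxy-3-oxopropanoate (racemic) | CCOC(=O)C(OC)C(=O)c1cc(OCc2ccccc2)c(OC)cc1OC
A4 | alternative 2 | 7-(benzyloxy)-2-[5-(benzyloxy)-2,4-dimethoxyphenyl]-3-iodo-5,6,8-trimethoxy-4H-chromen-4-one | COc1cc(OC)c(-c2oc3c(OC)c(OCc4ccccc4)c(OC)c(OC)c3c(=O)c2I)cc1OCc1ccccc1
A5 | alternative 2 | 1-[4-(benzyloxy)-2,3,5,6-tetramethoxyphenyl]-3-[5-(benzyloxy)-2,4-dimethoxyphenyl]prop-2-yn-1-one | COc1c(C(=O)C#Cc2cc(OCc3ccccc3)c(OC)cc2OC)c(OC)c(OC)c(OCc2ccccc2)c1OC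
A6 | alternative 2 | iodine monochloride | ClI
A7 | alternative 3 | 7-(benzyloxy)-2-[5-(benzyloxy)-2,4-dimethoxyphenyl]-5,8-dihydroxy-3,6-dimethoxy-4H-chromen-4-one | COc1cc(OC)c(-c2oc3c(O)c(OCc4ccccc4)c(OC)c(O)c3c(=O)c2OC)cc1OCc1ccccc1
A8 | alternative 3 | 4-{6-[5-(benzyloxy)-2,4-dimethoxyphenyl]-5-methoxy-4-oxo-4H-pyran-2-yl}-3-(benzyloxy)-4-hydroxy-2-methoxycyclobut-2-en-1-one (racemic) | COC1=C(OCc2ccccc2)C(O)(c2cc(=O)c(OC)c(-c3cc(OCc4ccccc4)c(OC)cc3OC)o2)C1=O
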